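**The question.** How much complex with two exchanged stands at the end of red, and which form leads in each new flask?

in all of them: starting complex 20 mM

| run | incoming ligand | leaving ligand | remark | time |
|---|---|---|---|---|
| Friday's | 0.66 equiv | 1 equiv | run made earlier |  |
| Saturday's | 3.9 equiv | 1 equiv | run made earlier |  |
| teal | 1.00 equiv | 1.00 equiv |  | 3.0 d |
| red | 2.50 equiv | 1.00 equiv |  | 3.0 d |
| violet | 0.500 equiv | 1.00 equiv |  | 3.0 d |

| run | time / h | complex with two exchanged / % | complex with one exchanged / % |
|---|---|---|---|
| Friday's | 3.00 | 1.5 | 13.4 |
| Friday's | 10.0 | 7.8 | 20.4 |
| Friday's | 20.0 | 8.2 | 25.4 |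
| Friday's | 30.0 | 11.3 | 23.9 |
| Friday's | 40.0 | 11.6 | 24.9 |
| Friday's | 48.0 | 12.5 | 26.9 |
| Saturday's | 4.00 | 20.2 | 26.4 |
| Saturday's | 6.00 | 25.3 | 25.8 |
| Saturday's | 12.0 | 26.0 | 16.5 |
| Saturday's | 20.0 | 21.5 | 10.0 |
| Saturday's | 30.0 | 15.0 | 4.6 |
| Saturday's | 48.0 | 6.4 | 1.4 |

(readings scatter by 1 percentage point)
* which of these holds the largest part of the starting complex at the end of teal (starting complex / complex with one exchanged / complex with three exchanged / complex with two exchanged)
* which of these holds the largest part of the starting complex at the end of red (starting complex / complex with one exchanged / complex with three exchanged / complex with two exchanged)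
* which of these holds the largest part of the starting complex at the end of violet (starting complex / complex with one exchanged / complex with three exchanged / complex with two exchanged)
* how much complex with two exchanged is there at the end of red, in percent of the starting complex charged


**The puzzle.** Saturday's flask, charged with 3.9 equiv of incoming ligand, holds 6.4% of complex with two exchanged at 48.0 h. Friday's flask, charged with 0.66 equiv, holds 12.5% at 48.0 h. That is about half as much from the larger charge.

**The ladder.** I ask for the end state first. Each exchange spends one incoming ligand, and a complex has 3 places. For red, 0.833 is the fill, the incoming ligand charged per complex divided by those places. Friday's fill is 0.220. Saturday's is 1.30, above 1, so its complex can pass through two-exchanged to the top.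

**A test.** Friday's last readings give a ratio of two-exchanged to one-exchanged of 0.465. Applied equally to each rung, it gives 0.673 exchanges per complex, against 0.66 equiv charged.

**My reckoning.** On a ladder with the same ratio on each rung and its incoming ligand spent, a fill above 0.5 puts the top rung ahead, and one below puts starting complex ahead. Teal has 0.333 and violet 0.167, both below that mark, and red's fill is above it, so I expect starting complex ahead in teal and violet and three-exchanged ahead in red. Red's empty part, 0.167, is smaller than Friday's fill, so on this ladder, counted from the top, red resembles Friday's flask with two-exchanged in the place of one-exchanged. I therefore expect red's two-exchanged somewhat under Friday's last reading of 26.9% of one-exchanged. Red also runs longer than Friday's last reading.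

**The forecast.** It names starting complex for teal, complex with three exchanged for red and starting complex for violet, and gives 27% of two-exchanged for red, "with three-exchanged dominant". My expectation for two-exchanged lies a little lower.

**The flask.** Teal gives starting complex, 42.5%; red gives complex with three exchanged, 61.2%; violet gives starting complex, 65.0%. Red holds 22.7% of two-exchanged, so the forecast held.

    starting complex + incoming ligand ⇌ leaving ligand + complex with one exchanged (K = 0.400, k = 0.110 L mol⁻¹ min⁻¹)
    complex with one exchanged + incoming ligand ⇌ leaving ligand + complex with two exchanged (K = 0.280, k = 0.340 L mol⁻¹ min⁻¹)
    complex with two exchanged + incoming ligand ⇌ leaving ligand + complex with three exchanged (K = 0.380, k = 0.160 L mol⁻¹ min⁻¹)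
    leaving ligand → by-product carried off (k = 0.00580 min⁻¹)

**Not quite resting.** Red still has 4.3% of its incoming ligand at 3.00 d. By 30.0 d, two-exchanged is 21.0% and three-exchanged 66.7%. A neighbour of red charged with 6.20 equiv has a fill of 2.07, so 51.7% of its incoming ligand should be spare. It ends with 52% left and 0% of two-exchanged.

The readings stem from a simulated flask on assumed constants; scatter was added.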